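**Plan**

1. Retrosynthesis cuts, in order: the two ester C–O bonds (feruloyl on the propyl chain, p-coumaroyl on C3–CH2), the C3–CH2–O bond (back to an iodide), the ring bond O1–C2, the ring A aryl–C3 bond, and the cyclopropane formed from a ring B styrene.
2. Enabling feature: O1 on C2 and the oxygen on the exocyclic CH2 are 1,3-related through C3, so C2, C3 and that CH2 can be the three carbons of a cyclopropane. C2 is benzylic to ring B, whose para oxygen stabilises positive charge there, and the ring A phenol oxygen sits five atoms from C2.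
3. Forward: ring B styrene → enantioselective cyclopropanation → decarboxylative borylation → Suzuki–Miyaura union with the ring A bromophenol. Electrophile-triggered strain-release opening of the cyclopropane then closes the dihydrofuran ring and leaves CH2I on C3.
4. Chain joining: iodide → p-coumarate by carboxylate alkylation, propanol → ferulate by Steglich esterification, then one global desilylation.
5. Stereochemistry: the ring B-bearing cyclopropane carbon is set by the chiral copper catalyst. The neighbouring carbon (future C3) is re-set trans to it in the borylation and retained in the coupling. C2 arises by inversion in the ring opening, which turns the trans-cyclopropane into the trans-(2R,3R)-dihydrobenzofuran.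

Key step: step 9

Remark: with styrene the (S,S)-tert-butyl bis(oxazoline) ligand is known to favour the (1R,2R)-trans cyclopropane ester, so the (R,R) ligand is taken here to deliver the (1S,2S) series.

**Route**

Step 1
Reactants: 1 4-(3-hydroxypropyl)-2-methoxyphenol (dihydroconiferyl alcohol)
Product: 2 2-bromo-4-(3-hydroxypropyl)-6-methoxyphenol
Conditions: NBS (1.0 equiv), i-Pr2NH (10 mol%), CH2Cl2, 0 °C
Reagents that add atoms: N-bromosuccinimide, O=C1CCC(=O)N1Br
Why: Electrophilic aromatic bromination; the free hydroxyl directs ortho and its para position is blocked by the propanol chain, so bromine should enter at the one open position next to the OH.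

Step 2
Reactants: 3 (E)-3-(4-hydroxyphenyl)prop-2-enoic acid (p-coumaric acid)
Product: 5 (E)-3-{4-[tri(propan-2-yl)silyloxy]phenyl}prop-2-enoic acid, via bis-silylated coumarate 4 (not isolated)
Conditions: TIPSCl (2.3 equiv), imidazole, DMF, rt; then 1 M HCl (aq)/THF, rt
Reagents that add atoms: triisopropylsilyl chloride, CC(C)[Si](Cl)(C(C)C)C(C)C
Why: Silylation of phenol and acid followed by selective hydrolysis of the labile silyl ester (protecting-group installation); the aryl silyl ether is stable to dilute acid.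

Step 3
Reactants: 6 (E)-3-(4-hydroxy-3-methoxyphenyl)prop-2-enoic acid (ferulic acid)
Product: 8 (E)-3-{3-methoxy-4-[tri(propan-2-yl)silyloxy]phenyl}prop-2-enoic acid, via bis-silylated ferulate 7 (not isolated)
Conditions: TIPSCl (2.3 equiv), imidazole, DMF, rt; then 1 M HCl (aq)/THF, rt
Reagents that add atoms: triisopropylsilyl chloride, CC(C)[Si](Cl)(C(C)C)C(C)C
Why: Same silylation and selective silyl ester hydrolysis as in step 2.

Step 4
Reactants: 9 4-ethenyl-2-methoxyphenol (4-vinylguaiacol)
Product: 10 (4-ethenyl-2-methoxyphenoxy)tri(propan-2-yl)silane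
Conditions: TIPSCl (1.1 equiv), imidazole, DMF, 0 °C → rt
Reagents that add atoms: triisopropylsilyl chloride, CC(C)[Si](Cl)(C(C)C)C(C)C
Why: Silyl ether formation; the bulky silyl ether keeps ring B electron-rich but shields it in the later electrophilic step and is base-tolerant enough for steps 6 to 8.

Step 5
Reactants: 10 (4-ethenyl-2-methoxyphenoxy)tri(propan-2-yl)silane; 11 ethyl diazoacetate
Product: 12 ethyl (1S,2S)-2-{3-methoxy-4-[tri(propan-2-yl)silyloxy]phenyl}cyclopropane-1-carboxylate
Conditions: (CuOTf)2·C6H6 (0.5 mol%), 2,2'-(propane-2,2-diyl)bis[(4R)-4-tert-butyl-4,5-dihydro-1,3-oxazole] (1.2 mol%), CH2Cl2, 0 °C → rt, slow addition of 11 (1.5 equiv); chromatography to remove the cis ester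
Reagents that add atoms: none
Why: Copper–bis(oxazoline)-catalysed asymmetric carbene transfer (cyclopropanation); the C2-symmetric ligand controls which face of the styrene is attacked and so sets the aryl-bearing carbon as S, the trans ester being favoured.

Step 6
Reactants: 12 ethyl (1S,2S)-2-{3-methoxy-4-[tri(propan-2-yl)silyloxy]phenyl}cyclopropane-1-carboxylate
Product: 13 (1S,2S)-2-{3-methoxy-4-[tri(propan-2-yl)silyloxy]phenyl}cyclopropane-1-carboxylic acid
Conditions: LiOH·H2O (3 equiv), THF/MeOH/H2O, 0 °C → rt; 1 M HCl to pH 3 at 0 °C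
Reagents that add atoms: lithium hydroxide, [Li+].[OH-]
Why: Ester saponification; the cyclopropane is base-stable and the hindered aryl silyl ether should survive brief hydroxide treatment at room temperature.

Step 7
Reactants: 13 (1S,2S)-2-{3-methoxy-4-[tri(propan-2-yl)silyloxy]phenyl}cyclopropane-1-carboxylic acid
Product: 15 2-[(1S,2S)-2-{3-methoxy-4-[tri(propan-2-yl)silyloxy]phenyl}cyclopropyl]-4,4,5,5-tetramethyl-1,3,2-dioxaborolane, via N-acyloxyphthalimide 14 (not isolated)
Conditions: N-hydroxyphthalimide, DIC, DMAP (cat.), CH2Cl2, rt, filter; then NiCl2·6H2O (10 mol%), 4,4'-dimethoxy-2,2'-bipyridine (13 mol%), MgBr2·OEt2, premixed B2pin2/MeLi (3 equiv), THF/DMF, 0 °C → rt; chromatography to remove any cis boronate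
Reagents that add atoms: bis(pinacolato)diboron, CC1(C)OB(OC1(C)C)B1OC(C)(C)C(C)(C)O1; N-hydroxyphthalimide (its atoms stay only in intermediate 14), ON1C(=O)c2ccccc2C1=O
Why: Carbodiimide activation to the redox-active ester, then nickel-catalysed decarboxylative borylation; the cyclopropyl σ-radical formed on loss of CO2 should be borylated on the face away from the aryl group, so the aryl-bearing stereocentre is untouched and the future C3 is set trans to it.

Step 8
Reactants: 15 2-[(1S,2S)-2-{3-methoxy-4-[tri(propan-2-yl)silyloxy]phenyl}cyclopropyl]-4,4,5,5-tetramethyl-1,3,2-dioxaborolane; 2 2-bromo-4-(3-hydroxypropyl)-6-methoxyphenol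
Product: 16 4-(3-hydroxypropyl)-2-methoxy-6-[(1S,2S)-2-{3-methoxy-4-[tri(propan-2-yl)silyloxy]phenyl}cyclopropyl]phenol
Conditions: Pd(OAc)2 (5 mol%), SPhos (10 mol%), K3PO4 (3.5 equiv), toluene/H2O (20:1), 90 °C
Reagents that add atoms: none
Why: Suzuki–Miyaura coupling (oxidative addition of the aryl bromide to zerovalent palladium, transmetalation of the cyclopropylboronate with retention at carbon, reductive elimination); the free phenol and alcohol are tolerated and the trans-(1S,2S) geometry should be carried over.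

Step 9
Reactants: 16 4-(3-hydroxypropyl)-2-methoxy-6-[(1S,2S)-2-{3-methoxy-4-[tri(propan-2-yl)silyloxy]phenyl}cyclopropyl]phenol
Product: 17 3-[(2R,3R)-3-(iodomethyl)-7-methoxy-2-{3-methoxy-4-[tri(propan-2-yl)silyloxy]phenyl}-2,3-dihydro-1-benzofuran-5-yl]propan-1-ol
Conditions: NIS (1.05 equiv), NaHCO3 (2 equiv), CH2Cl2/MeCN (4:1), −40 → 0 °C, dark
Reagents that add atoms: N-iodosuccinimide, O=C1CCC(=O)N1I
Why: Proposed new method: iodonium transfer from N-iodosuccinimide to the unsubstituted cyclopropane carbon (corner attack) polarises its bond to the ring B-bearing carbon, where positive charge is stabilised in a quinone-methide-like way by the para silyloxy group, and the ring A phenol oxygen attacks that carbon anti to the departing CH2 as the strained bond (about 27 kcal/mol) breaks. The closest known reaction type is the electrophilic halocyclisation of cyclopropanes carrying a tethered oxygen nucleophile (1,3-halofunctionalisation, the homologue of alkene iodoetherification); a phenol on the aryl group of a 1,2-diarylcyclopropane has not been used as the nucleophile. The dihydrofuran ring closes in the 5-exo-tet mode, the breaking C–C bond being exocyclic to the forming ring. C3 of the product is the untouched ring A-bearing cyclopropane carbon (set trans in step 7, retained in step 8), and C2 is set by inversion at the ring B-bearing carbon, which converts the trans-cyclopropane into the trans-dihydrobenzofuran; an SN1-like opening should converge on the same, more stable trans isomer. The step needs chemoselectivity for the cyclopropane over aromatic iodination and regioselectivity for cleavage of the CH2–C(ring B) bond over the aryl-flanked C1–C2 bond: both ortho positions and the para position of the only free phenol are substituted, ring B is masked as a bulky silyl ether, no strong acid is formed (succinimide is the by-product and NaHCO3 buffers), and only the desired cleavage can be assisted by the phenol through a five-membered transition state.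

Step 10
Reactants: 17 3-[(2R,3R)-3-(iodomethyl)-7-methoxy-2-{3-methoxy-4-[tri(propan-2-yl)silyloxy]phenyl}-2,3-dihydro-1-benzofuran-5-yl]propan-1-ol; 5 (E)-3-{4-[tri(propan-2-yl)silyloxy]phenyl}prop-2-enoic acid
Product: 18 [(2R,3S)-5-(3-hydroxypropyl)-7-methoxy-2-{3-methoxy-4-[tri(propan-2-yl)silyloxy]phenyl}-2,3-dihydro-1-benzofuran-3-yl]methyl (E)-3-{4-[tri(propan-2-yl)silyloxy]phenyl}prop-2-enoate
Conditions: 5 (1.5 equiv), Cs2CO3 (0.8 equiv), DMF, 45 °C
Reagents that add atoms: none
Why: SN2 alkylation of a caesium carboxylate by the primary iodide in a dipolar aprotic solvent; the weakly basic carboxylate should favour substitution over elimination, the free primary alcohol is inert, and neither stereocentre is touched.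

Step 11
Reactants: 18 [(2R,3S)-5-(3-hydroxypropyl)-7-methoxy-2-{3-methoxy-4-[tri(propan-2-yl)silyloxy]phenyl}-2,3-dihydro-1-benzofuran-3-yl]methyl (E)-3-{4-[tri(propan-2-yl)silyloxy]phenyl}prop-2-enoate; 8 (E)-3-{3-methoxy-4-[tri(propan-2-yl)silyloxy]phenyl}prop-2-enoic acid
Product: 19 3-[(2R,3S)-7-methoxy-2-{3-methoxy-4-[tri(propan-2-yl)silyloxy]phenyl}-3-({[(E)-3-{4-[tri(propan-2-yl)silyloxy]phenyl}prop-2-enoyl]oxy}methyl)-2,3-dihydro-1-benzofuran-5-yl]propyl (E)-3-{3-methoxy-4-[tri(propan-2-yl)silyloxy]phenyl}prop-2-enoate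
Conditions: 8 (1.3 equiv), DIC, DMAP (10 mol%), CH2Cl2, 0 °C → rt
Reagents that add atoms: none
Why: Steglich esterification; the propanol hydroxyl is the only free OH in 18, so acylation should be site-specific.

Step 12
Reactants: 19 3-[(2R,3S)-7-methoxy-2-{3-methoxy-4-[tri(propan-2-yl)silyloxy]phenyl}-3-({[(E)-3-{4-[tri(propan-2-yl)silyloxy]phenyl}prop-2-enoyl]oxy}methyl)-2,3-dihydro-1-benzofuran-5-yl]propyl (E)-3-{3-methoxy-4-[tri(propan-2-yl)silyloxy]phenyl}prop-2-enoate
Product: 20 (+)-Boehmenan X, 3-[(2R,3S)-2-(4-hydroxy-3-methoxyphenyl)-3-({[(E)-3-(4-hydroxyphenyl)prop-2-enoyl]oxy}methyl)-7-methoxy-2,3-dihydro-1-benzofuran-5-yl]propyl (E)-3-(4-hydroxy-3-methoxyphenyl)prop-2-enoate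
Conditions: TBAF (3.5 equiv), AcOH (4 equiv), THF, 0 °C → rt
Reagents that add atoms: none
Why: Fluoride-induced cleavage of the three aryl silyl ethers (desilylation); acetic acid buffers the phenoxides so that the cinnamate esters and the benzylic aryl ether should survive, and no stereocentre is affected.

**Compound list**

1 | 4-(3-hydroxypropyl)-2-methoxyphenol (dihydroconiferyl alcohol) | COc1cc(CCCO)ccc1O | starting material
2 | 2-bromo-4-(3-hydroxypropyl)-6-methoxyphenol | COc1cc(CCCO)cc(Br)c1O | intermediate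
3 | (E)-3-(4-hydroxyphenyl)prop-2-enoic acid (p-coumaric acid) | OC(=O)/C=C/c1ccc(O)cc1 | starting material
4 | tri(propan-2-yl)silyl (E)-3-{4-[tri(propan-2-yl)silyloxy]phenyl}prop-2-enoate (not isolated) | CC(C)[Si](C(C)C)(C(C)C)OC(=O)/C=C/c1ccc(O[Si](C(C)C)(C(C)C)C(C)C)cc1 | intermediate
5 | (E)-3-{4-[tri(propan-2-yl)silyloxy]phenyl}prop-2-enoic acid | OC(=O)/C=C/c1ccc(O[Si](C(C)C)(C(C)C)C(C)C)cc1 | intermediate
6 | (E)-3-(4-hydroxy-3-methoxyphenyl)prop-2-enoic acid (ferulic acid) | COc1cc(/C=C/C(=O)O)ccc1O | starting material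
7 | tri(propan-2-yl)silyl (E)-3-{3-methoxy-4-[tri(propan-2-yl)silyloxy]phenyl}prop-2-enoate (not isolated) | COc1cc(/C=C/C(=O)O[Si](C(C)C)(C(C)C)C(C)C)ccc1O[Si](C(C)C)(C(C)C)C(C)C | intermediate
8 | (E)-3-{3-methoxy-4-[tri(propan-2-yl)silyloxy]phenyl}prop-2-enoic acid | COc1cc(/C=C/C(=O)O)ccc1O[Si](C(C)C)(C(C)C)C(C)C | intermediate
9 | 4-ethenyl-2-methoxyphenol (4-vinylguaiacol) | COc1cc(C=C)ccc1O | starting material
10 | (4-ethenyl-2-methoxyphenoxy)tri(propan-2-yl)silane | COc1cc(C=C)ccc1O[Si](C(C)C)(C(C)C)C(C)C | intermediate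
11 | ethyl diazoacetate | CCOC(=O)C=[N+]=[N-] | starting material
12 | ethyl (1S,2S)-2-{3-methoxy-4-[tri(propan-2-yl)silyloxy]phenyl}cyclopropane-1-carboxylate (trans) | CCOC(=O)[C@H]1C[C@@H]1c1ccc(O[Si](C(C)C)(C(C)C)C(C)C)c(OC)c1 | intermediate
13 | (1S,2S)-2-{3-methoxy-4-[tri(propan-2-yl)silyloxy]phenyl}cyclopropane-1-carboxylic acid | OC(=O)[C@H]1C[C@@H]1c1ccc(O[Si](C(C)C)(C(C)C)C(C)C)c(OC)c1 | intermediate
14 | 1,3-dioxoisoindolin-2-yl (1S,2S)-2-{3-methoxy-4-[tri(propan-2-yl)silyloxy]phenyl}cyclopropane-1-carboxylate (not isolated) | O=C(ON1C(=O)c2ccccc2C1=O)[C@H]1C[C@@H]1c1ccc(O[Si](C(C)C)(C(C)C)C(C)C)c(OC)c1 | intermediate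
15 | 2-[(1S,2S)-2-{3-methoxy-4-[tri(propan-2-yl)silyloxy]phenyl}cyclopropyl]-4,4,5,5-tetramethyl-1,3,2-dioxaborolane (trans) | CC1(C)OB(OC1(C)C)[C@H]1C[C@@H]1c1ccc(O[Si](C(C)C)(C(C)C)C(C)C)c(OC)c1 | intermediate
16 | 4-(3-hydroxypropyl)-2-methoxy-6-[(1S,2S)-2-{3-methoxy-4-[tri(propan-2-yl)silyloxy]phenyl}cyclopropyl]phenol (trans) | COc1cc(CCCO)cc([C@H]2C[C@@H]2c2ccc(O[Si](C(C)C)(C(C)C)C(C)C)c(OC)c2)c1O | intermediate
17 | 3-[(2R,3R)-3-(iodomethyl)-7-methoxy-2-{3-methoxy-4-[tri(propan-2-yl)silyloxy]phenyl}-2,3-dihydro-1-benzofuran-5-yl]propan-1-ol (2,3-trans) | OCCCc1cc(OC)c2c(c1)[C@@H](CI)[C@H](c1ccc(O[Si](C(C)C)(C(C)C)C(C)C)c(OC)c1)O2 | intermediate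
18 | [(2R,3S)-5-(3-hydroxypropyl)-7-methoxy-2-{3-methoxy-4-[tri(propan-2-yl)silyloxy]phenyl}-2,3-dihydro-1-benzofuran-3-yl]methyl (E)-3-{4-[tri(propan-2-yl)silyloxy]phenyl}prop-2-enoate | OCCCc1cc(OC)c2c(c1)[C@@H](COC(=O)/C=C/c1ccc(O[Si](C(C)C)(C(C)C)C(C)C)cc1)[C@H](c1ccc(O[Si](C(C)C)(C(C)C)C(C)C)c(OC)c1)O2 | intermediate
19 | tris(triisopropylsilyl) ether of Boehmenan X (all three phenols silylated; 2R,3S) | COc1cc(/C=C/C(=O)OCCCc2cc(OC)c3c(c2)[C@@H](COC(=O)/C=C/c2ccc(O[Si](C(C)C)(C(C)C)C(C)C)cc2)[C@H](c2ccc(O[Si](C(C)C)(C(C)C)C(C)C)c(OC)c2)O3)ccc1O[Si](C(C)C)(C(C)C)C(C)C | intermediate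
20 | (+)-Boehmenan X (2R,3S) | COc1cc(/C=C/C(=O)OCCCc2cc(OC)c3c(c2)[C@@H](COC(=O)/C=C/c2ccc(O)cc2)[C@H](c2ccc(O)c(OC)c2)O3)ccc1O | target

**Step count**

Total step count: 12. Longest linear sequence: 9 steps (steps 4 to 12, from 9 to 20).

**Steps most likely to fail**

1. Step 9 (proposed new method). The electrophile may instead attack the more electron-rich, aryl-flanked C1–C2 bond of the cyclopropane, which would lead to a six-membered chroman, or it may iodinate the aromatic rings. The fallback sets out from 16 and comes back at 17. 16 is treated with Hg(OCOCF3)2 in CH2Cl2 at −20 °C to give the alkylmercury trifluoroacetate F1. This solvomercuration of a cyclopropane with participation of an internal hydroxyl is a known reaction type: the metal attacks the least substituted ring carbon with inversion and the oxygen enters at the carbon best able to carry positive charge. The CH2 carbon is therefore addressed, the C1–C2 bond is left alone, and no electrophilic halogen meets the free phenol. Iododemercuration of F1 with I2 in CH2Cl2 then introduces the halogen in a separate step and gives 17.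

2. Step 8. Transmetalation of the secondary cyclopropylboronate to the hindered, electron-rich bromophenol may be slow, so that protodeboronation and loss of the aryl silyl ether in hot aqueous base take over. The fallback sets out from 2 and from 14 (isolated for this purpose) and comes back at 16. Both hydroxyls of 2 are protected with 3,4-dihydro-2H-pyran and PPTS to give the bis(tetrahydropyranyl) ether F2. Bromine–lithium exchange (n-BuLi, THF, −78 °C) and ZnCl2 give the arylzinc chloride F3. Nickel-catalysed decarboxylative Negishi-type coupling of F3 with 14 (NiCl2(MeOCH2CH2OMe), 4,4'-di-tert-butyl-2,2'-bipyridine, THF/DMF, rt) joins the aryl group directly to the cyclopropyl radical, trans to ring B, and gives the protected diarylcyclopropane F4. PPTS in MeOH removes both acetals and returns 16. This route needs neither the boronate nor aqueous base.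

3. Step 10. Substitution at the β-branched carbon may be slow enough that base-induced loss of HI toward the exocyclic alkene, followed by aromatisation to a benzofuran, competes. The fallback sets out from 17 and comes back at 19; it replaces carboxylate alkylation by acylation of an alcohol and reverses the order in which the two esters are made. 17 is converted without base into the diol F5 by tin hydride-mediated aerobic radical hydroxylation (Bu3SnH, dry air, toluene, 0 °C → rt, then PPh3). The unhindered propanol hydroxyl of F5 is esterified first with 8 (1.0 equiv, DIC, DMAP, CH2Cl2, −20 °C) to give the mono-ferulate F6. The remaining hydroxymethyl group is then acylated with 5 (DIC, DMAP) to give 19.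

**Further compounds**

F1 | step 9 | {[(2R,3R)-5-(3-hydroxypropyl)-7-methoxy-2-{3-methoxy-4-[tri(propan-2-yl)silyloxy]phenyl}-2,3-dihydro-1-benzofuran-3-yl]methyl}mercury trifluoroacetate | OCCCc1cc(OC)c2c(c1)[C@@H](C[Hg]OC(=O)C(F)(F)F)[C@H](c1ccc(O[Si](C(C)C)(C(C)C)C(C)C)c(OC)c1)O2
F2 | step 8 | 2-{3-[3-bromo-5-methoxy-4-(oxan-2-yloxy)phenyl]propoxy}oxane (mixture of acetal epimers) | COc1cc(CCCOC2CCCCO2)cc(Br)c1OC1CCCCO1
F3 | step 8 | chloro{3-methoxy-2-(oxan-2-yloxy)-5-[3-(oxan-2-yloxy)propyl]phenyl}zinc (not isolated) | COc1cc(CCCOC2CCCCO2)cc([Zn]Cl)c1OC1CCCCO1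
F4 | step 8 | bis(tetrahydropyranyl) ether of 16, (1S,2S)-trans | COc1cc(CCCOC2CCCCO2)cc([C@H]2C[C@@H]2c2ccc(O[Si](C(C)C)(C(C)C)C(C)C)c(OC)c2)c1OC1CCCCO1
F5 | step 10 | 3-[(2R,3S)-3-(hydroxymethyl)-7-methoxy-2-{3-methoxy-4-[tri(propan-2-yl)silyloxy]phenyl}-2,3-dihydro-1-benzofuran-5-yl]propan-1-ol | OCCCc1cc(OC)c2c(c1)[C@@H](CO)[C@H](c1ccc(O[Si](C(C)C)(C(C)C)C(C)C)c(OC)c1)O2
F6 | step 10 | 3-[(2R,3S)-3-(hydroxymethyl)-7-methoxy-2-{3-methoxy-4-[tri(propan-2-yl)silyloxy]phenyl}-2,3-dihydro-1-benzofuran-5-yl]propyl (E)-3-{3-methoxy-4-[tri(propan-2-yl)silyloxy]phenyl}prop-2-enoate | COc1cc(/C=C/C(=O)OCCCc2cc(OC)c3c(c2)[C@@H](CO)[C@H](c2ccc(O[Si](C(C)C)(C(C)C)C(C)C)c(OC)c2)O3)ccc1O[Si](C(C)C)(C(C)C)C(C)C
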